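Flavan numbering is used (upper half O1, C2–C8a; lower half primed). Retrosynthetic cuts, in order: CH3–O8 and the O4' silyl group; the ketal bond C8a–O5' together with the C4=C4a alkene (both traced to a C5' phenoxide and a C4 pivalate); the C8–O bond; the biaryl bond C8–C6'.
Enabling feature: in the carbocycle C4a–C5–C6–C7–C8–C8a the oxygens on C7 and C8 are neighbours and C8 lies para to the C5 oxygen. A carboxylic acid hung from O7 through one stereogenic carbon can therefore reach C8 of a C5 phenol by closing a six-membered 1,4-dioxan-2-one.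
Forward order: both pyran rings come with the starting flavonoids. The halves are joined at C8–C6' by Suzuki–Miyaura coupling, and the temporary dioxanone ring closes on C8 with dearomatisation. Methoxide then removes it while the dihydrofuran ring C8–C8a–O–C5'–C6' closes, and O8-methylation and desilylation finish the route.
Stereochemistry: C2 comes from (2S)-pinocembrin, C2' from asymmetric hydrogenation of a wogonin-derived flavone, and C4' from Mitsunobu inversion of the cis alcohol. C8 comes from the lactate ether (made by inversion of benzyl lactate), and C8a from the cis fusion that the five-membered ring enforces.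

Key step: step 18

Remark 1: commercial natural (2S)-pinocembrin is taken to be enantiopure.
Remark 2: rotation about the tetra-ortho-substituted C8–C6' bond is hindered, so 18–21 are expected as two atropisomers. They are drawn without an axial descriptor and carried on together, because the axis stops being a stereogenic unit when C8 becomes sp3 in step 18.

Step 1
Reactants: 1 (2S)-pinocembrin; 2 benzyl lactate (antipode chosen for 8S in step 18)
Product: 3 benzyl 2-[(2S)-5-hydroxy-4-oxoflavan-7-yloxy]propanoate
Conditions: PPh3, DIAD, THF, 0 °C → rt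
Reagents that add atoms: none
Why: Mitsunobu etherification: only the acidic 7-OH reacts because the 5-OH is hydrogen-bonded to C4=O, the neutral medium leaves the base-sensitive C2 centre alone, and SN2 displacement at the lactate carbon inverts its configuration.

Step 2
Reactants: 3 benzyl 2-[(2S)-5-hydroxy-4-oxoflavan-7-yloxy]propanoate
Product: 4 benzyl 2-[(2S,4S)-4,5-dihydroxyflavan-7-yloxy]propanoate (2,4-cis)
Conditions: NaBH4, THF–i-PrOH, 0 °C → rt
Reagents that add atoms: none
Why: Borohydride reduction of a flavanone: axial hydride delivery to the half-chair with equatorial 2-phenyl should give the cis (4S) alcohol, the ester is inert in isopropanol, and removal of the ketone ends the risk of C2 racemisation by retro-oxa-Michael opening in the later basic steps.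

Step 3
Reactants: 4 benzyl 2-[(2S,4S)-4,5-dihydroxyflavan-7-yloxy]propanoate
Product: 5 benzyl 2-[(2S,4S)-5-benzyloxy-4-hydroxyflavan-7-yloxy]propanoate
Conditions: BnBr, K2CO3, DMF, rt
Reagents that add atoms: benzyl bromide, BrCc1ccccc1
Why: Williamson etherification: carbonate deprotonates only the phenol, which is no longer chelated, the benzylic alcohol stays free, and α-aryloxypropanoates are configurationally stable to carbonate bases.

Step 4
Reactants: 5 benzyl 2-[(2S,4S)-5-benzyloxy-4-hydroxyflavan-7-yloxy]propanoate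
Product: 6 benzyl 2-[(2S,4S)-5-benzyloxy-4-pivaloyloxyflavan-7-yloxy]propanoate
Conditions: PivCl, Et3N, DMAP (cat.), CH2Cl2, 0 °C → rt
Reagents that add atoms: pivaloyl chloride, CC(C)(C)C(=O)Cl
Why: DMAP-catalysed acylation installs the later leaving group as an ester that methoxide attacks slowly, and 4-acyloxyflavans with a fully etherified A ring are bench-stable and ionise only under Lewis acids.

Step 5
Reactants: 6 benzyl 2-[(2S,4S)-5-benzyloxy-4-pivaloyloxyflavan-7-yloxy]propanoate
Product: 7 benzyl 2-[(2S,4S)-5-benzyloxy-8-bromo-4-pivaloyloxyflavan-7-yloxy]propanoate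
Conditions: NBS, CH2Cl2, −78 → 0 °C
Reagents that add atoms: N-bromosuccinimide, O=C1CCC(=O)N1Br
Why: Electrophilic aromatic bromination: in 5,7-di-O-alkylated flavans C8 is attacked in preference to C6, which sits between two alkoxy groups, as is well established for O-benzylated flavan-3-ols, and this is why O5 is etherified before halogenation.

Step 6
Reactants: 7 benzyl 2-[(2S,4S)-5-benzyloxy-8-bromo-4-pivaloyloxyflavan-7-yloxy]propanoate
Product: 8 the corresponding 8-(pinacolatoboryl) compound
Conditions: HBpin, Et3N, PdCl2(MeCN)2 (cat.), SPhos (cat.), 1,4-dioxane, 80 °C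
Reagents that add atoms: pinacolborane, [H]B1OC(C)(C)C(C)(C)O1
Why: Miyaura borylation with pinacolborane and a dialkylbiarylphosphine suits electron-rich di-ortho-substituted aryl bromides, and the amine base spares both esters and the lactate centre.

Step 7
Reactants: 9 wogonin (5,7-dihydroxy-8-methoxyflavone)
Product: 10 5-hydroxy-7,8-dimethoxyflavone
Conditions: MeI (1 equiv), K2CO3, acetone, rt
Reagents that add atoms: iodomethane, CI
Why: Williamson methylation is selective for the 7-OH because the 5-OH is chelated to the C4 carbonyl and reacts only on heating.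

Step 8
Reactants: 10 5-hydroxy-7,8-dimethoxyflavone
Product: 11 5-benzyloxy-7,8-dimethoxyflavone
Conditions: BnBr, K2CO3, DMF, 70 °C
Reagents that add atoms: benzyl bromide, BrCc1ccccc1
Why: Williamson benzylation of the chelated phenol under forcing conditions is harmless on the achiral, base-stable flavone and covers the acidic OH before the base-activated hydrogenation catalyst and the Mitsunobu step.

Step 9
Reactants: 11 5-benzyloxy-7,8-dimethoxyflavone
Product: 12 (2S,4S)-5-benzyloxy-7,8-dimethoxyflavan-4-ol (2,4-cis)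
Conditions: [Ru(cod)(2-methylallyl)2] (cat.), chiral SINpEt·HBF4 (cat., the enantiomer that gives 2S), KOt-Bu (cat.), H2 (120 bar), toluene–hexane, 40 °C
Reagents that add atoms: none
Why: Ruthenium–NHC-catalysed asymmetric hydrogenation of flavones: the catalyst selects the face of C2=C3 and sets 2S, the carbonyl is then reduced from the axial direction to the cis (4S) alcohol, the homogeneous catalyst leaves the benzyl ether alone, and any minor enantiomer becomes a separable diastereomer after step 15.

Step 10
Reactants: 12 (2S,4S)-5-benzyloxy-7,8-dimethoxyflavan-4-ol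
Product: 13 (2S,4R)-5-benzyloxy-7,8-dimethoxyflavan-4-yl benzoate (2,4-trans)
Conditions: PhCO2H, PPh3, DIAD, toluene, −20 °C → rt
Reagents that add atoms: benzoic acid, OC(=O)c1ccccc1
Why: Mitsunobu inversion sets 4R: SN2 displacement gives the pseudo-axial trans ester, which also relieves peri strain with the 5-benzyloxy group, so any leakage through the benzylic cation should lead to the same trans product by axial capture.

Step 11
Reactants: 13 (2S,4R)-5-benzyloxy-7,8-dimethoxyflavan-4-yl benzoate
Product: 14 (2S,4R)-5-benzyloxy-7,8-dimethoxyflavan-4-ol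
Conditions: K2CO3 (cat.), MeOH–THF, rt
Reagents that add atoms: none
Why: Base-catalysed transesterification cleaves the acyl–oxygen bond, so the C4–O bond and its configuration are untouched and the basic medium suppresses benzylic solvolysis.

Step 12
Reactants: 14 (2S,4R)-5-benzyloxy-7,8-dimethoxyflavan-4-ol
Product: 15 (2S,4R)-7,8-dimethoxyflavan-4,5-diol
Conditions: H2 (1 atm), Pd/C, EtOAc, rt
Reagents that add atoms: none
Why: Hydrogenolysis of the aryl benzyl ether in a neutral solvent is faster than cleavage of the ring C2–O and C4–OH bonds, and the benzyl group must leave here because the last unmasking (step 17) is also a hydrogenolysis that has to keep O5' covered.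

Step 13
Reactants: 15 (2S,4R)-7,8-dimethoxyflavan-4,5-diol
Product: 16 (2S,4R)-4,5-bis(tert-butyldimethylsilyloxy)-7,8-dimethoxyflavan
Conditions: TBSOTf (2.4 equiv), 2,6-lutidine, CH2Cl2, −78 → 0 °C
Reagents that add atoms: tert-butyldimethylsilyl triflate, CC(C)(C)[Si](C)(C)OS(=O)(=O)C(F)(F)F
Why: Silylation with a silyl triflate and a hindered base covers phenol and hindered benzylic alcohol in one operation, giving two silyl ethers that fluoride can later tell apart (aryl before alkyl).

Step 14
Reactants: 16 (2S,4R)-4,5-bis(tert-butyldimethylsilyloxy)-7,8-dimethoxyflavan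
Product: 17 (2S,4R)-4,5-bis(tert-butyldimethylsilyloxy)-6-iodo-7,8-dimethoxyflavan
Conditions: NIS, MeCN, 0 °C → rt
Reagents that add atoms: N-iodosuccinimide, O=C1CCC(=O)N1I
Why: Electrophilic aromatic iodination has only one position to choose, C6 (the later C6'), which is ortho to two oxygens and para to O1, while the unactivated 2-phenyl ring does not compete.

Step 15
Reactants: 8 upper 8-boronate; 17 lower 6-iodide
Product: 18 C8–C6' biaryl (O5 benzyl, C4 pivalate, O7 lactate benzyl ester; O5' and O4' TBS)
Conditions: SPhos Pd G3 (cat.), K3PO4, toluene–H2O (10:1), 90 °C, 8 in excess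
Reagents that add atoms: none
Why: Suzuki–Miyaura coupling with a bulky dialkylbiarylphosphine is the standard entry to tetra-ortho-substituted biaryls: all four ortho groups are oxygen-linked and slim at the first atom, the shorter-route boronate is used in excess against protodeboronation, and neither half is a flavanone any longer, so hot base cannot racemise C2 or C2'.

Step 16
Reactants: 18 C8–C6' biaryl
Product: 20 C5'-acetate of the biaryl (O4' TBS kept), via C5'-phenol 19 (not isolated)
Conditions: TBAF (1.1 equiv), THF, 0 °C; then Ac2O, 0 °C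
Reagents that add atoms: acetic anhydride, CC(=O)OC(C)=O
Why: Fluoride cleaves aryl silyl ethers much faster than secondary alkyl ones and the ammonium phenoxide is acetylated in the same flask, so any phenol already freed by the base of step 15 converges on the same acetate.

Step 17
Reactants: 20 C5'-acetate of the biaryl
Product: 21 2-aryloxypropanoic acid of the 8-aryl-5-hydroxy-4-pivaloyloxyflavan (C5'-OAc, C4'-OTBS)
Conditions: H2 (1 atm), Pd/C, EtOAc, rt; filtered, concentrated cold and used at once
Reagents that add atoms: none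
Why: One neutral hydrogenolysis frees the C5 phenol and the acid together, which avoids both the saponification that the aryl acetate would not survive and any base that would expel pivalate from an ortho-hydroxybenzyl ester; the crowded, twisted arenes cannot lie flat on palladium, so the C4 and C4' C–O bonds should persist as they do in debenzylations of oligomeric flavans.

Step 18
Reactants: 21 2-aryloxypropanoic acid of the 8-aryl-5-hydroxy-4-pivaloyloxyflavan
Product: 22 (8S)-lactone-bridged 8-aryl chromandienone (1,4-dioxan-2-one fused across C7–C8)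
Conditions: PhI(OAc)2 (1.05 equiv), 4 Å MS, MeCN–CH2Cl2, −20 → 0 °C
Reagents that add atoms: none
Why: The C5 phenol exchanges with acetate at iodine(III), departure of iodobenzene leaves phenoxenium character at the para carbon C8, and the carboxyl oxygen of the O7 tether bonds to C8 with loss of a proton, giving the C5 dienone. The closest known reaction is the iodine(III) dearomatising lactonisation of phenols bearing a carboxylic acid, in the variant where a lactic acid ether of a resorcinol delivers oxygen to the para carbon and gives p-quinol dioxanones. The six-membered ring closes by 6-exo-trig attack on the quinoid C8=C8a bond (C7, inside the ring, stays sp2), so the delocalised cation sets no strict geometric limit. C8 is controlled by the tether carbon: the planar enol ether and ester units force a boat-like dioxanone in which the C8 aryl group and one tether substituent take the flagpole sites, so one face should be favoured, and the lactate antipode is chosen to give 8S. The step needs chemoselectivity (only the free C5 phenol binds iodine, and the acetate removes the hydroquinone-ether character of the lower ring), site selectivity (para C8 over the ortho C–H carbon C6, which the tether could also reach, as found for tethered resorcinols) and survival of the C4 pivalate (weak acid only, non-ionising solvent, low temperature). Both atropisomers should converge because the axis disappears when C8 becomes sp3.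

Step 19
Reactants: 22 (8S)-lactone-bridged 8-aryl chromandienone
Product: 25 (8S,8aS)-pentacyclic 8-hydroxy-7-methoxy ketal enone (O4' TBS), via hydroxy-ester phenol 23 (not isolated), via C7-lactate ketal 24 (not isolated)
Conditions: NaOMe (5 equiv), MeOH–THF, −20 °C → rt; AcOH quench
Reagents that add atoms: sodium methoxide, C[O-].[Na+]
Why: Proposed new method: methoxide cleaves the aryl acetate and opens the lactone (23); the C5' phenoxide, held on the aryl-bearing face, adds to C8a (the β-carbon of the C5 enone) and the enolate expels the C4 pivalate (addition–E1cB, overall SN2'), giving ketal 24 with C4=C4a; addition–elimination of methoxide at the vinylogous ester carbon C7 then swaps lactate for methoxy. The closest known reaction types are SN2' substitution of Morita–Baylis–Hillman esters by phenoxides and ketal-forming oxa-Michael additions to β-alkoxyenones, and 8aS follows because the five-membered ring can only be cis-fused to the C8 centre.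

Step 20
Reactants: 25 (8S,8aS)-pentacyclic 8-hydroxy-7-methoxy ketal enone
Product: 26 4'-O-TBS-6''-demethoxyneocalycopterone
Conditions: NaH (1.2 equiv), MeI, THF–DMF, 0 °C
Reagents that add atoms: iodomethane, CI
Why: Williamson methylation of the only free hydroxyl: the tertiary quinol-type OH is acidified by its ketal and vinylogous ester neighbours, the small electrophile reaches it, and the near-stoichiometric hydride is consumed before the C3 hydrogens can be touched.

Step 21
Reactants: 26 4'-O-TBS-6''-demethoxyneocalycopterone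
Product: 27 6''-demethoxyneocalycopterone
Conditions: TBAF, AcOH (1:1), THF, 0 °C → rt
Reagents that add atoms: none
Why: Buffered fluoride desilylation breaks only the Si–O bond, so the ionisable benzylic C4'–O bond keeps its R configuration and the ketal and enone see neither strong acid nor strong base.

Compound list
1 | (2S)-pinocembrin, (2S)-5,7-dihydroxyflavanone | Oc1cc(O)c2C(=O)C[C@@H](c3ccccc3)Oc2c1 | starting material
2 | benzyl lactate (one enantiomer; lactate stereochemistry not shown here or below) | CC(O)C(=O)OCc1ccccc1 | starting material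
3 | benzyl 2-[(2S)-5-hydroxy-4-oxoflavan-7-yloxy]propanoate | CC(Oc1cc(O)c2C(=O)C[C@@H](c3ccccc3)Oc2c1)C(=O)OCc1ccccc1 | intermediate
4 | benzyl 2-[(2S,4S)-4,5-dihydroxyflavan-7-yloxy]propanoate | CC(Oc1cc(O)c2c(c1)O[C@H](c1ccccc1)C[C@@H]2O)C(=O)OCc1ccccc1 | intermediate
5 | benzyl 2-[(2S,4S)-5-benzyloxy-4-hydroxyflavan-7-yloxy]propanoate | CC(Oc1cc(OCc3ccccc3)c2c(c1)O[C@H](c1ccccc1)C[C@@H]2O)C(=O)OCc1ccccc1 | intermediate
6 | benzyl 2-[(2S,4S)-5-benzyloxy-4-pivaloyloxyflavan-7-yloxy]propanoate | CC(Oc1cc(OCc3ccccc3)c2c(c1)O[C@H](c1ccccc1)C[C@@H]2OC(=O)C(C)(C)C)C(=O)OCc1ccccc1 | intermediate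
7 | benzyl 2-[(2S,4S)-5-benzyloxy-8-bromo-4-pivaloyloxyflavan-7-yloxy]propanoate | CC(Oc1cc(OCc3ccccc3)c2c(c1Br)O[C@H](c1ccccc1)C[C@@H]2OC(=O)C(C)(C)C)C(=O)OCc1ccccc1 | intermediate
8 | benzyl 2-[(2S,4S)-5-benzyloxy-8-(pinacolatoboryl)-4-pivaloyloxyflavan-7-yloxy]propanoate | CC(Oc1cc(OCc3ccccc3)c2c(c1B4OC(C)(C)C(C)(C)O4)O[C@H](c1ccccc1)C[C@@H]2OC(=O)C(C)(C)C)C(=O)OCc1ccccc1 | intermediate
9 | wogonin, 5,7-dihydroxy-8-methoxyflavone | COc1c(O)cc(O)c2c1oc(cc2=O)-c1ccccc1 | starting material
10 | 5-hydroxy-7,8-dimethoxyflavone | COc1c(OC)cc(O)c2c1oc(cc2=O)-c1ccccc1 | intermediate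
11 | 5-benzyloxy-7,8-dimethoxyflavone | COc1c(OC)cc(OCc3ccccc3)c2c1oc(cc2=O)-c1ccccc1 | intermediate
12 | (2S,4S)-5-benzyloxy-7,8-dimethoxyflavan-4-ol (cis) | COc1cc(OCc2ccccc2)c2c(c1OC)O[C@H](c1ccccc1)C[C@@H]2O | intermediate
13 | (2S,4R)-5-benzyloxy-7,8-dimethoxyflavan-4-yl benzoate (trans) | COc1cc(OCc2ccccc2)c2c(c1OC)O[C@H](c1ccccc1)C[C@H]2OC(=O)c1ccccc1 | intermediate
14 | (2S,4R)-5-benzyloxy-7,8-dimethoxyflavan-4-ol (trans) | COc1cc(OCc2ccccc2)c2c(c1OC)O[C@H](c1ccccc1)C[C@H]2O | intermediate
15 | (2S,4R)-7,8-dimethoxyflavan-4,5-diol | COc1cc(O)c2c(c1OC)O[C@H](c1ccccc1)C[C@H]2O | intermediate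
16 | (2S,4R)-4,5-bis(tert-butyldimethylsilyloxy)-7,8-dimethoxyflavan | COc1cc(O[Si](C)(C)C(C)(C)C)c2c(c1OC)O[C@H](c1ccccc1)C[C@H]2O[Si](C)(C)C(C)(C)C | intermediate
17 | (2S,4R)-4,5-bis(tert-butyldimethylsilyloxy)-6-iodo-7,8-dimethoxyflavan | COc1c(I)c(O[Si](C)(C)C(C)(C)C)c2c(c1OC)O[C@H](c1ccccc1)C[C@H]2O[Si](C)(C)C(C)(C)C | intermediate
18 | C8–C6' biaryl: upper (2S,4S)-5-OBn-4-OPiv-flavan with O7 CH(CH3)CO2Bn; lower (2'S,4'R)-5',4'-bis-OTBS-7',8'-dimethoxyflavan | CC(Oc1cc(OCc3ccccc3)c2c(c1-c5c(O[Si](C)(C)C(C)(C)C)c6c(c(OC)c5OC)O[C@H](c7ccccc7)C[C@H]6O[Si](C)(C)C(C)(C)C)O[C@H](c1ccccc1)C[C@@H]2OC(=O)C(C)(C)C)C(=O)OCc1ccccc1 | intermediate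
19 | biaryl as 18 with free C5'-OH (present as its ammonium phenoxide) | CC(Oc1cc(OCc3ccccc3)c2c(c1-c5c(O)c6c(c(OC)c5OC)O[C@H](c7ccccc7)C[C@H]6O[Si](C)(C)C(C)(C)C)O[C@H](c1ccccc1)C[C@@H]2OC(=O)C(C)(C)C)C(=O)OCc1ccccc1 | intermediate (not isolated)
20 | biaryl as 18 with C5'-OAc | CC(Oc1cc(OCc3ccccc3)c2c(c1-c5c(OC(C)=O)c6c(c(OC)c5OC)O[C@H](c7ccccc7)C[C@H]6O[Si](C)(C)C(C)(C)C)O[C@H](c1ccccc1)C[C@@H]2OC(=O)C(C)(C)C)C(=O)OCc1ccccc1 | intermediate
21 | 2-aryloxypropanoic acid of the (2S,4S)-8-aryl-5-hydroxy-4-pivaloyloxyflavan (C5'-OAc, C4'-OTBS) | CC(Oc1cc(O)c2c(c1-c5c(OC(C)=O)c6c(c(OC)c5OC)O[C@H](c7ccccc7)C[C@H]6O[Si](C)(C)C(C)(C)C)O[C@H](c1ccccc1)C[C@@H]2OC(=O)C(C)(C)C)C(=O)O | intermediate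
22 | (8S)-lactone-bridged 8-aryl chromandienone: C5 ketone, C6=C7 and C4a=C8a alkenes, O7–CH(CH3)–C(=O)–O–C8 ring | CC1OC2=CC(=O)C3=C(O[C@H](c4ccccc4)C[C@@H]3OC(=O)C(C)(C)C)[C@]2(OC1=O)c1c(OC(C)=O)c2c(c(OC)c1OC)O[C@H](c1ccccc1)C[C@H]2O[Si](C)(C)C(C)(C)C | intermediate
23 | dienone as 22 with lactone opened (C8-OH, methyl ester) and free C5'-OH | CC(OC2=CC(=O)C3=C(O[C@H](c4ccccc4)C[C@@H]3OC(=O)C(C)(C)C)[C@]2(O)c1c(O)c2c(c(OC)c1OC)O[C@H](c1ccccc1)C[C@H]2O[Si](C)(C)C(C)(C)C)C(=O)OC | intermediate (not isolated)
24 | (8S,8aS)-pentacyclic ketal enone with C8-OH and O7 CH(CH3)CO2Me | CC(OC1=CC(=O)C2=CC[C@@H](c3ccccc3)O[C@]23Oc2c4c(c(OC)c(OC)c2[C@]13O)O[C@H](c1ccccc1)C[C@H]4O[Si](C)(C)C(C)(C)C)C(=O)OC | intermediate (not isolated)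
25 | (8S,8aS)-pentacyclic ketal enone with C7-OMe, C8-OH, C4'-OTBS | COC1=CC(=O)C2=CC[C@@H](c3ccccc3)O[C@]23Oc2c4c(c(OC)c(OC)c2[C@]13O)O[C@H](c1ccccc1)C[C@H]4O[Si](C)(C)C(C)(C)C | intermediate
26 | 4'-O-TBS-6''-demethoxyneocalycopterone | COC1=CC(=O)C2=CC[C@@H](c3ccccc3)O[C@]23Oc2c4c(c(OC)c(OC)c2[C@]13OC)O[C@H](c1ccccc1)C[C@H]4O[Si](C)(C)C(C)(C)C | intermediate
27 | 6''-demethoxyneocalycopterone (2S,8S,8aS,2'S,4'R) | COC1=CC(=O)C2=CC[C@@H](c3ccccc3)O[C@]23Oc2c4c(c(OC)c(OC)c2[C@]13OC)O[C@H](c1ccccc1)C[C@H]4O | target

Total step count: 21. Longest linear sequence: 15 steps (steps 7–21, from wogonin).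

Steps most likely to fail

Step 19 (new method). Methoxide may add to C8a or strip the pivalate before the phenoxide closes. Slow rotation about C8–C6' may hold O5' away from C8a. The oxa-Michael equilibrium may also stay on the open side. The fallback uses known reactions one at a time, sets out from 22 and returns at 25. Hydrazine acetate in DMF at 0 °C removes only the aryl acetate and gives the lactone phenol F1. A catalytic sulfonic acid (PPTS or CSA, CH2Cl2) closes the phenol on C8a as an acid-catalysed ketal-forming oxa-Michael addition to the β-alkoxyenone, giving the saturated β-pivaloyloxy ketone F2. DBU then eliminates pivalic acid by E1cB to the lactone-bridged pentacyclic enone F3. Only then does NaOMe in MeOH open the lactone and exchange the C7 ether to reach 25.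

Step 18 (key step). The C4 pivalate may be lost by ionisation next to the free phenol, facial selectivity at C8 may be poor, or the lower ring may be oxidised instead. The fallback gives up delivery by the tether, sets out from 21 and returns at 26. Trimethylsilyldiazomethane turns the acid into the methyl ester phenol F4. PhI(OAc)2 in methanol then traps C8 with the solvent (p-quinol ether formation) to give the 8-methoxy dienone F5 as two C8 epimers, which are separated. NaOMe in MeOH, as in step 19, takes the 8S epimer straight to 26, so steps 19 and 20 are bypassed.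

Step 15. Protodeboronation of the 2,6-dioxygenated boronate may outrun transmetalation at the tetra-ortho-substituted junction, and the hot base may wear down the silyl ether and the esters. The fallback reverses the polarity and drops boron and base, sets out from 17 and 7 and returns at 18. Iodine–magnesium exchange on 17 (i-PrMgCl·LiCl, THF, −30 °C) followed by ZnCl2 gives the arylzinc chloride F6. This is joined to bromide 7 by Negishi coupling (Pd-PEPPSI-IPent or Pd/RuPhos, THF–NMP, 60 °C), conditions that tolerate both esters.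

Further compounds
F1 | step 19 | lactone-bridged dienone as 22 with free C5'-OH | CC1OC2=CC(=O)C3=C(O[C@H](c4ccccc4)C[C@@H]3OC(=O)C(C)(C)C)[C@]2(OC1=O)c1c(O)c2c(c(OC)c1OC)O[C@H](c1ccccc1)C[C@H]2O[Si](C)(C)C(C)(C)C
F2 | step 19 | lactone-bridged C8a ketal with saturated C4a–H and C4-OPiv (C4a epimers) | CC1OC2=CC(=O)C3[C@@H](OC(=O)C(C)(C)C)C[C@@H](c4ccccc4)O[C@]35Oc3c6c(c(OC)c(OC)c3[C@]25OC1=O)O[C@H](c1ccccc1)C[C@H]6O[Si](C)(C)C(C)(C)C
F3 | step 19 | lactone-bridged (8S,8aS)-pentacyclic ketal enone with C4=C4a | CC1OC2=CC(=O)C3=CC[C@@H](c4ccccc4)O[C@]35Oc3c6c(c(OC)c(OC)c3[C@]25OC1=O)O[C@H](c1ccccc1)C[C@H]6O[Si](C)(C)C(C)(C)C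
F4 | step 18 | methyl ester of acid 21 | CC(Oc1cc(O)c2c(c1-c5c(OC(C)=O)c6c(c(OC)c5OC)O[C@H](c7ccccc7)C[C@H]6O[Si](C)(C)C(C)(C)C)O[C@H](c1ccccc1)C[C@@H]2OC(=O)C(C)(C)C)C(=O)OC
F5 | step 18 | (8S)-8-aryl-8-methoxy chromandienone with O7 CH(CH3)CO2Me, C4-OPiv, C5'-OAc | CC(OC2=CC(=O)C3=C(O[C@H](c4ccccc4)C[C@@H]3OC(=O)C(C)(C)C)[C@]2(OC)c1c(OC(C)=O)c2c(c(OC)c1OC)O[C@H](c1ccccc1)C[C@H]2O[Si](C)(C)C(C)(C)C)C(=O)OC
F6 | step 15 | (2S,4R)-4,5-bis(tert-butyldimethylsilyloxy)-7,8-dimethoxyflavan-6-ylzinc chloride | COc1c([Zn]Cl)c(O[Si](C)(C)C(C)(C)C)c2c(c1OC)O[C@H](c1ccccc1)C[C@H]2O[Si](C)(C)C(C)(C)C
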